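The five-membered ring (C1 ketone, C2=C3, C4 bearing acetoxy and carboxyheptyl, C5 bearing pentenyl) is not assembled as a five-membered ring. A cobalt-carbonyl-catalysed two-carbon ring expansion of a 1-alkynylcyclopropanol, made from cyclopropanone hemiacetal and the chain-bearing terminal alkyne, gives the 3-alkylcyclopent-2-enone in one operation. The carbinol carbon becomes C1, the alkyne carbons become C5 and C4, and the cyclopropane methylenes become C2 and C3. The step exploits the 1,3-relation of the C1 carbonyl to the chain-bearing C4. The enone then allows catalytic enantioselective conjugate boration at C4; boron, a masked hydroxyl, directs anti alkylation at C5 before stereoretentive oxidation and acetylation.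

Key step: step 3

Assumption: cyclopropanone ethyl hemiacetal and (Z)-1-bromopent-2-ene are taken as purchasable.
Assumption: the copper complex of (S,S)-QuinoxP* is taken to add boron to the enantioface that gives the (S)-boronate; if the sense is opposite, (R,R)-QuinoxP* is used with no other change.

Step 1
Reactants: 1 dec-9-ynoic acid
Product: 2 tert-butyl dec-9-ynoate
Conditions: Cl3CC(=NH)OtBu, BF3·OEt2 (cat.), CH2Cl2/cyclohexane, rt
Reagents that add atoms: tert-butyl 2,2,2-trichloroacetimidate, CC(C)(C)OC(=N)C(Cl)(Cl)Cl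
Why: Acid-catalysed imidate esterification masks the acid as a tert-butyl ester that should survive the Grignard, amide-base and oxidation steps and is removed by acid at the end.

Step 2
Reactants: 2 tert-butyl dec-9-ynoate; 3 1-ethoxycyclopropan-1-ol
Product: 4 tert-butyl 10-(1-hydroxycyclopropyl)dec-9-ynoate
Conditions: 2 (2.2 equiv), EtMgBr (2.1 equiv), THF, 0 → 40 °C; then 3, 0 → 50 °C; aq NH4Cl
Reagents that add atoms: none
Why: One equivalent of the alkynylmagnesium bromide deprotonates the hemiacetal, which collapses to cyclopropanone, and a second equivalent adds to it (1,2-addition of an alkynyl Grignard reagent); the hindered tert-butyl ester is not attacked by the weakly nucleophilic acetylide.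

Step 3
Reactants: 4 tert-butyl 10-(1-hydroxycyclopropyl)dec-9-ynoate
Product: 5 tert-butyl 8-(3-oxocyclopent-1-en-1-yl)octanoate
Conditions: Co2(CO)8 (10 mol %), P(O-2-iPrC6H4)3 (20 mol %), DME, reflux, Ar
Reagents that add atoms: none
Why: The alkyne binds Co2(CO)6 (zerovalent cobalt); the strained cyclopropanol then opens by a 1,2-shift of one ring methylene from the carbinol carbon onto the metal-bound alkyne, so that the carbinol becomes the ketone, and C–C reductive elimination followed by protonolysis of the C–Co bond by the former hydroxyl proton releases the conjugated enone. The closest known reaction type is the cobalt-carbonyl-mediated rearrangement of 1-(1-alkynyl)cyclopropanols to cyclopent-2-enones, a relative of the Pauson–Khand manifold. The one ring that closes does so by metallacycle reductive elimination between the migrated methylene and the distal alkyne carbon, a ring-expansion closure and not a polar cyclisation. No stereocenter is created. The step needs ring growth by two atoms and not by one (a 2-alkylidenecyclobutanone), and it needs the chain on the β-carbon of the enone; the first is secured by the dicobalt complex engaging both alkyne carbons, the second by the chain sitting on the distal alkyne carbon. The tert-butyl ester and the saturated chain should be inert to the catalyst.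

Step 4
Reactants: 5 tert-butyl 8-(3-oxocyclopent-1-en-1-yl)octanoate
Product: 6 tert-butyl 8-[(1S)-3-oxo-1-(4,4,5,5-tetramethyl-1,3,2-dioxaborolan-2-yl)cyclopentyl]octanoate
Conditions: B2pin2 (1.5 equiv), Cu(MeCN)4PF6 (10 mol %), (S,S)-QuinoxP* (12 mol %), LiOtBu (15 mol %), DMSO, rt; aq NH4Cl
Reagents that add atoms: bis(pinacolato)diboron, CC1(C)OB(OC1(C)C)B1OC(C)(C)C(C)(C)O1
Why: Copper-catalysed enantioselective conjugate boration of a β-substituted cyclic enone: the bisphosphine-bound boryl complex of monovalent copper adds to the β-carbon from one enantioface, so the boron-bearing quaternary stereocenter (future C4) is set by the catalyst.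

Step 5
Reactants: 6 tert-butyl 8-[(1S)-3-oxo-1-(4,4,5,5-tetramethyl-1,3,2-dioxaborolan-2-yl)cyclopentyl]octanoate
Product: 7 tert-butyl 8-[(1R)-4-oxo-1-(4,4,5,5-tetramethyl-1,3,2-dioxaborolan-2-yl)cyclopent-2-en-1-yl]octanoate
Conditions: LiN(SiMe3)2 (1.05 equiv), THF, −78 °C; then PhS(Cl)=NtBu (1.2 equiv), −78 °C
Reagents that add atoms: none
Why: Kinetic deprotonation at the α-methylene remote from the quaternary carbon, then sulfinimidoyl-chloride dehydrogenation of the lithium enolate (S-sulfenylation and syn-elimination at low temperature), gives the enone; the other α-carbon cannot be dehydrogenated because its neighbour is quaternary, and the descriptor changes from S to R only through the priority rules.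

Step 6
Reactants: 7 tert-butyl 8-[(1R)-4-oxo-1-(4,4,5,5-tetramethyl-1,3,2-dioxaborolan-2-yl)cyclopent-2-en-1-yl]octanoate; 8 (Z)-1-bromopent-2-ene
Product: 9 tert-butyl 8-[(1S,5S)-4-oxo-5-[(2Z)-pent-2-en-1-yl]-1-(4,4,5,5-tetramethyl-1,3,2-dioxaborolan-2-yl)cyclopent-2-en-1-yl]octanoate
Conditions: LiN(SiMe3)2 (1.05 equiv), THF, −78 °C; then 8 (1.5 equiv), DMPU, −78 → −40 °C; AcOH quench
Reagents that add atoms: none
Why: α′-Alkylation of the cross-conjugated lithium dienolate (the only enolisable position) by SN2 at the primary allylic bromide; the electrophile should enter anti to the C–B bond of the adjacent quaternary carbon (bulk of the pinacol boronate plus σ(C–B) donation, as with β-silyl enolates), which sets C5 with the pentenyl group cis to the chain.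

Step 7
Reactants: 9 tert-butyl 8-[(1S,5S)-4-oxo-5-[(2Z)-pent-2-en-1-yl]-1-(4,4,5,5-tetramethyl-1,3,2-dioxaborolan-2-yl)cyclopent-2-en-1-yl]octanoate
Product: 10 tert-butyl 8-[(1R,5S)-1-hydroxy-4-oxo-5-[(2Z)-pent-2-en-1-yl]cyclopent-2-en-1-yl]octanoate
Conditions: NaBO3·4H2O, THF/H2O (1:1), 0 °C → rt
Reagents that add atoms: sodium perborate tetrahydrate, [Na+].[O-]OB=O.O.O.O.O
Why: Stereoretentive oxidation of the tertiary allylic pinacol boronate (1,2-shift of carbon from boron to oxygen in the peroxoborate, no allylic transposition) turns the C–B bond into the C4–OH bond, trans to the pentenyl group.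

Step 8
Reactants: 10 tert-butyl 8-[(1R,5S)-1-hydroxy-4-oxo-5-[(2Z)-pent-2-en-1-yl]cyclopent-2-en-1-yl]octanoate
Product: 11 tert-butyl 8-[(1R,5S)-1-acetoxy-4-oxo-5-[(2Z)-pent-2-en-1-yl]cyclopent-2-en-1-yl]octanoate
Conditions: Ac2O (3 equiv), Sc(OTf)3 (2 mol %), MeCN, −20 °C
Reagents that add atoms: acetic anhydride, CC(=O)OC(C)=O
Why: Lewis-acid-catalysed acylation of the hindered tertiary alcohol under non-basic conditions avoids enolisation at C5, so neither epimerisation nor elimination is expected.

Step 9
Reactants: 11 tert-butyl 8-[(1R,5S)-1-acetoxy-4-oxo-5-[(2Z)-pent-2-en-1-yl]cyclopent-2-en-1-yl]octanoate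
Product: 12 8-[(1R,5S)-1-acetoxy-4-oxo-5-[(2Z)-pent-2-en-1-yl]cyclopent-2-en-1-yl]octanoic acid
Conditions: CF3CO2H/CH2Cl2 (1:4), 0 °C → rt
Reagents that add atoms: none
Why: Acidolysis of the tert-butyl ester with loss of 2-methylpropene; the tertiary allylic acetate should not ionise because its cation would be conjugated to the enone carbonyl, and the acidic medium leaves C5 and the Z-alkene untouched.

Compound list
1 | dec-9-ynoic acid | C#CCCCCCCCC(=O)O | starting material
2 | tert-butyl dec-9-ynoate | C#CCCCCCCCC(=O)OC(C)(C)C | intermediate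
3 | 1-ethoxycyclopropan-1-ol (cyclopropanone ethyl hemiacetal) | CCOC1(O)CC1 | starting material
4 | tert-butyl 10-(1-hydroxycyclopropyl)dec-9-ynoate | CC(C)(C)OC(=O)CCCCCCCC#CC1(O)CC1 | intermediate
5 | tert-butyl 8-(3-oxocyclopent-1-en-1-yl)octanoate | CC(C)(C)OC(=O)CCCCCCCC1=CC(=O)CC1 | intermediate
6 | tert-butyl 8-[(1S)-3-oxo-1-(4,4,5,5-tetramethyl-1,3,2-dioxaborolan-2-yl)cyclopentyl]octanoate | CC(C)(C)OC(=O)CCCCCCC[C@]1(B2OC(C)(C)C(C)(C)O2)CC(=O)CC1 | intermediate
7 | tert-butyl 8-[(1R)-4-oxo-1-(4,4,5,5-tetramethyl-1,3,2-dioxaborolan-2-yl)cyclopent-2-en-1-yl]octanoate | CC(C)(C)OC(=O)CCCCCCC[C@]1(B2OC(C)(C)C(C)(C)O2)CC(=O)C=C1 | intermediate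
8 | (Z)-1-bromopent-2-ene | CC/C=C\CBr | starting material
9 | tert-butyl 8-[(1S,5S)-4-oxo-5-[(2Z)-pent-2-en-1-yl]-1-(4,4,5,5-tetramethyl-1,3,2-dioxaborolan-2-yl)cyclopent-2-en-1-yl]octanoate (boron trans to pentenyl) | CC/C=C\C[C@@H]1C(=O)C=C[C@@]1(CCCCCCCC(=O)OC(C)(C)C)B2OC(C)(C)C(C)(C)O2 | intermediate
10 | tert-butyl 8-[(1R,5S)-1-hydroxy-4-oxo-5-[(2Z)-pent-2-en-1-yl]cyclopent-2-en-1-yl]octanoate | CC/C=C\C[C@@H]1C(=O)C=C[C@@]1(CCCCCCCC(=O)OC(C)(C)C)O | intermediate
11 | tert-butyl 8-[(1R,5S)-1-acetoxy-4-oxo-5-[(2Z)-pent-2-en-1-yl]cyclopent-2-en-1-yl]octanoate | CC/C=C\C[C@@H]1C(=O)C=C[C@@]1(CCCCCCCC(=O)OC(C)(C)C)OC(C)=O | intermediate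
12 | 8-[(1R,5S)-1-acetoxy-4-oxo-5-[(2Z)-pent-2-en-1-yl]cyclopent-2-en-1-yl]octanoic acid | CC/C=C\C[C@@H]1C(=O)C=C[C@@]1(CCCCCCCC(=O)O)OC(C)=O | target

Total step count: 9
Longest linear sequence: 9 steps (1 → 12)

Steps most likely to fail

Step 6. The hindered cross-conjugated dienolate may alkylate slowly, with competing O-alkylation, SN2′ attack or loss of alkene geometry in the allylic bromide, and facial selectivity may erode if the temperature has to be raised. The fallback sets out from 7. The same dienolate is alkylated with the smaller and more reactive 1-bromopent-2-yne (LiN(SiMe3)2, THF/DMPU, −78 °C) to give tert-butyl 8-[(1S,5S)-4-oxo-5-(pent-2-yn-1-yl)-1-(4,4,5,5-tetramethyl-1,3,2-dioxaborolan-2-yl)cyclopent-2-en-1-yl]octanoate F1. Lindlar semi-hydrogenation (H2, Pd/CaCO3 poisoned with Pb(OAc)2, quinoline, EtOAc) then forms the Z-alkene and the route is rejoined at 9.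

Step 7. Under the basic peroxide the product may epimerise at C5 or open by retro-aldol cleavage, and the enone may be epoxidised. The fallback sets out from 9. Luche reduction (NaBH4, CeCl3·7H2O, MeOH, −78 °C) removes the enolisable ketone and gives tert-butyl 8-[(1S,4RS,5S)-4-hydroxy-5-[(2Z)-pent-2-en-1-yl]-1-(4,4,5,5-tetramethyl-1,3,2-dioxaborolan-2-yl)cyclopent-2-en-1-yl]octanoate F2. Perborate oxidation of the boronate then gives tert-butyl 8-[(1R,4RS,5R)-1,4-dihydroxy-5-[(2Z)-pent-2-en-1-yl]cyclopent-2-en-1-yl]octanoate F3. MnO2 in CH2Cl2 re-oxidises only the secondary allylic alcohol and the route is rejoined at 10.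

Step 5. The sulfur electrophile may react at the enolate oxygen or the syn-elimination may stall, and the boronate may suffer from the electrophilic reagent. The fallback sets out from 6. The kinetic lithium enolate is selenenylated (PhSeBr, THF, −78 °C) to tert-butyl 8-[(1R)-3-oxo-4-(phenylselanyl)-1-(4,4,5,5-tetramethyl-1,3,2-dioxaborolan-2-yl)cyclopentyl]octanoate F4 (mixture of epimers at the selenium-bearing carbon). Oxidation with one equivalent of mCPBA at −78 °C and warming with iPr2NH brings about selenoxide syn-elimination, and the route is rejoined at 7.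

Further compounds
F1 | step 6 | tert-butyl 8-[(1S,5S)-4-oxo-5-(pent-2-yn-1-yl)-1-(4,4,5,5-tetramethyl-1,3,2-dioxaborolan-2-yl)cyclopent-2-en-1-yl]octanoate | CCC#CC[C@@H]1C(=O)C=C[C@@]1(CCCCCCCC(=O)OC(C)(C)C)B2OC(C)(C)C(C)(C)O2
F2 | step 7 | tert-butyl 8-[(1S,4RS,5S)-4-hydroxy-5-[(2Z)-pent-2-en-1-yl]-1-(4,4,5,5-tetramethyl-1,3,2-dioxaborolan-2-yl)cyclopent-2-en-1-yl]octanoate | CC/C=C\C[C@@H]1C(O)C=C[C@@]1(CCCCCCCC(=O)OC(C)(C)C)B2OC(C)(C)C(C)(C)O2
F3 | step 7 | tert-butyl 8-[(1R,4RS,5R)-1,4-dihydroxy-5-[(2Z)-pent-2-en-1-yl]cyclopent-2-en-1-yl]octanoate | CC/C=C\C[C@@H]1C(O)C=C[C@@]1(CCCCCCCC(=O)OC(C)(C)C)O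
F4 | step 5 | tert-butyl 8-[(1R)-3-oxo-4-(phenylselanyl)-1-(4,4,5,5-tetramethyl-1,3,2-dioxaborolan-2-yl)cyclopentyl]octanoate | CC(C)(C)OC(=O)CCCCCCC[C@]1(B2OC(C)(C)C(C)(C)O2)CC(=O)C([Se]c2ccccc2)C1
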